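## Structural features

Cyclointegrin (23) is a tetracyclic flavone. Ring A (C4a–C8a) carries a free hydroxyl on C5, hydrogen-bonded to the C4 carbonyl, and a methoxy group on C7. The 4-pyranone ring C joins ring A to ring B, which sits on C2 and bears a hydroxyl on C4'. A fourth, eight-membered oxocine ring ties C3 to the C2' oxygen through CH2–CH2–C(CH3)2, so the C2=C3 bond of the pyranone is also the cis double bond of a 1-benzoxocine. There is no stereocentre, so no stereocentres stand next to each other; the only stereo-element is the ring-enforced cis geometry of C2=C3. The fragile groups are the tertiary alkyl aryl ether (it ionises under strong Brønsted or Lewis acid, which rules out Lewis-acid dealkylation late in the route), the electron-rich free phenols, and any benzyl ether whenever hydrogen and a metal are present. The real difficulty is the medium ring with its fully substituted C2=C3 bond and tertiary ether, together with three phenolic oxygens in three different states. The key step uses the arrangement on ring A in which C8a bears O1, the neighbouring C4a bears C4, and C4a lies next to the C5 oxygen: this is the 1,2-difunctionalisation pattern of a 3-alkoxyaryne, with the nucleophile on the remote carbon and the electrophile on the near one.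

## Logic of the disconnections

23 ⇒ 22. The two benzylic C–O bonds on O5 and O4' are cut. Both free phenols are masked by one group that hydrogenolysis removes without acid, which protects the tertiary ether. The phenols stay silent through organolithium, fluoride and acid steps. The forward step must spare the pyranone double bond, the methyl ether and the tertiary ether.

22 ⇒ 21. The O1–C2 bond is cut, opening the pyranone to an ortho-hydroxyaryl ketone whose enone carries a methoxy leaving group on the future C2. Closure is then an intramolecular addition–elimination at the correct oxidation level. Ring C disappears from the problem. The forward step needs a free phenol on ring A and conditions mild towards the tertiary ether.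

21 ⇒ 20 + 10. The O1–C8a and C4–C4a bonds are cut together, releasing ring A as an aryne equivalent and the rest as a carboxylic acid. The ortho relationship of O1 and C4 beside the C5 oxygen is what a 3-alkoxyaryne delivers. The gain is convergence into two fragments of similar size with the eight-membered ring already complete. The forward step needs regioselective addition to the aryne and acyl transfer that outruns protonation of the aryl anion.

10 ⇒ 8 ⇒ 5. The S–O bond of the sulfonate and the C6–Si bond are cut, leaving an aryl carbamate. Silicon is placed ortho to the oxygen that becomes the leaving group because that oxygen, as a carbamate, can direct lithiation to its single free ortho position. The forward step must lithiate there and not between the two ether oxygens or at the benzylic CH2.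

5 ⇒ 4 ⇒ 2 ⇒ 1. The carbamoyl C–O bond is cut, the phenolic C–O bond is traced back to an aryl–CHO bond (Baeyer–Villiger transform), and the benzyl ether is removed. The 1,2,4-oxygen pattern is thus bought with 1. The forward oxidation needs the aryl group to migrate in preference to hydrogen.

20 ⇒ 19 ⇒ 18. The ester O–CH3 and the enol O–CH3 bonds are cut, revealing a cyclic β-keto ester that already holds C4 and C2 of the flavone at the right oxidation levels. The forward steps need O- rather than C-methylation and an ester hydrolysis that leaves the enol ether intact.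

18 ⇒ 16 ⇒ 12 + 13. The ketone is traced to an enamine and C3–C4 to an alkene. The two carbons C4 and C5 with the ester are then excised by cutting C3–C4 and C5–C6 and rejoining C3 to C6, which contracts the eight-membered ring to a chromanone. No eight-membered ring closure is needed and the tertiary aryl ether is bought. The forward steps need enamine formation on a hindered aryl ketone and an alkene hydrogenation that spares the benzyl ether.

12 ⇒ 11. The benzyl ether is cut, leaving the purchasable hydroxychromanone. The forward step is a simple phenol alkylation.

## Other disconnections considered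

Alternative 1: The cut is at C4–C4a and O1–C2, giving phloroglucinol A2 and the β-keto ester 18. The forward key step heats the two near 240 °C: the arene is acylated, a phenolic oxygen condenses with the ring ketone, and the result is the 5,7-dihydroxyflavone A1. Selective methylation of the unchelated 7-hydroxyl and hydrogenolysis would finish the synthesis.
- In favour: it branches off from 18, needs no aryne precursor, and the symmetry of A2 removes any regiochemical question at the annulation. In step economy it is clearly the better plan, at roughly six steps from 11 against thirteen.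
- Against: a phenolic melt at 240 °C is a harsh setting for the tertiary alkyl aryl ether and the benzyl ether. Attack of the arene on the ketone carbon (coumarin formation) competes with the desired acylation. The α-substituted medium-ring keto ester should react sluggishly. The 7-methyl group must be added afterwards.
- Comparison: both plans deliver the full skeleton. The chosen plan sets both ring A bonds at 125 °C under mildly basic conditions, with the oxygen pattern already differentiated. Alternative 1 is shorter but less controlled, and is kept as the fallback for step 11.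

Alternative 2: The cut is in the middle of the two-carbon bridge, read as CH=CH. The forward key step is ring-closing metathesis of the 3-vinylflavone A4, which carries a 1,1-dimethylallyl ether on C2', with the second-generation Grubbs catalyst to give the didehydro compound A3.
- In favour: the flavone core would be built by classical chemistry, the cis alkene is the only possible outcome, and the gem-dimethyl group and twisted C2–C1' axis pre-organise the chain. One final hydrogenation would saturate the bridge and remove both benzyl groups, so on the end-game this alternative is better (one step against two).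
- Against: eight-membered ring closure by metathesis is slow. One alkene is neopentyl-like and the other is conjugated to the pyranone, so dimerisation or no reaction is a real risk. The 1,1-dimethylallyl aryl ether is prone to aromatic Claisen rearrangement and to ionisation on warming. Preparing A4 needs a 3-halogenation and vinylation of the flavone and a reverse prenylation of a hindered phenol.
- Comparison: the chosen plan never has to close the medium ring. The step count is estimated to be similar.

Alternative 3: The cut is at C1'–C2 and C2–C3, with C2 supplied by carbon monoxide A7. The forward key step treats the bromo ketone A6 with Pd(dba)2, Xantphos, A7 and Cs2CO3 to give the cyclic 1,3-diketone A5. Hydrogenolysis of three benzyl ethers and cyclodehydration would follow.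
- In favour: the step is atom-economic, and the product maps directly onto the flavone. Ring A enters as a symmetrical 2,6-bis(benzyloxy) unit, so no regiochemical control is needed, and on that point the alternative is better than the aryne plan.
- Against: carbonylative α-arylation is an intermolecular reaction type. Here it must close an eight-membered ring, and direct arylation without A7 (a seven-membered ring) and oligomerisation compete. The enolate of a di-ortho-substituted aryl ketone is hindered. A6 requires the tertiary alkyl aryl ether to be made intermolecularly, a bond the chosen plan buys.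
- Comparison: the step count is estimated to be comparable, with higher mechanistic risk at the ring-forming step.

Key step: step 11

Remarks on the chemistry:
- The two partners of step 11 were checked atom by atom against the target. The aryne carbon that bore the triflate becomes C4a and the one that bore silicon becomes C8a, so the structures are consistent and need no correction.
- The ring double bonds of 16, 17, 19, 20 and 21 are cis within the eight-membered ring (Z descriptors), the only geometry such a ring can hold. Compound 18 is racemic at C5 and largely enolised; that centre disappears in step 9.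
- Three design choices are made for safety: a peracid oxidation for 2 (it has no free hydroxyl for the alkaline peroxide variant), a secondary carbamate that leaves under mild base, and a poisoned catalyst for the alkene hydrogenation so that the benzyl ether survives.
- Compounds 1, 11 and 13 are assumed to be purchasable.

## Route

Step 1
Reactants: 1 2-hydroxy-4-methoxybenzaldehyde
Product: 2 2-(benzyloxy)-4-methoxybenzaldehyde
Conditions: BnBr, K2CO3, DMF, 60 °C
Reagents that add atoms: benzyl bromide, BrCc1ccccc1
Why: Williamson ether synthesis; the phenol is the only acidic site and K2CO3 in warm DMF should overcome its hydrogen bond to the aldehyde.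

Step 2
Reactants: 2 2-(benzyloxy)-4-methoxybenzaldehyde
Product: 4 2-(benzyloxy)-4-methoxyphenol, via aryl formate 3 (not isolated)
Conditions: mCPBA, CH2Cl2, 0 °C to rt; aq. NaHCO3 wash; K2CO3 (cat.), MeOH, rt
Reagents that add atoms: 3-chloroperoxybenzoic acid, OOC(=O)c1cccc(Cl)c1
Why: Baeyer–Villiger oxidation used in the Dakin sense: the electron-rich 2,4-dialkoxyaryl group migrates in preference to hydrogen to give formate 3, which mild methanolysis cleaves to the phenol.

Step 3
Reactants: 4 2-(benzyloxy)-4-methoxyphenol
Product: 5 2-(benzyloxy)-4-methoxyphenyl N-(propan-2-yl)carbamate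
Conditions: i-PrNCO, Et3N (cat.), CH2Cl2, rt
Reagents that add atoms: isopropyl isocyanate, CC(C)N=C=O
Why: Base-catalysed addition of the phenol to the isocyanate; the secondary carbamate directs lithiation and can later be removed under mild base by elimination.

Step 4
Reactants: 5 2-(benzyloxy)-4-methoxyphenyl N-(propan-2-yl)carbamate
Product: 8 2-(benzyloxy)-4-methoxy-6-(trimethylsilyl)phenyl N-(propan-2-yl)carbamate, via N-silylated carbamate 6 (not isolated), via doubly silylated carbamate 7 (not isolated)
Conditions: TBSOTf, TMEDA, Et2O, 0 °C to rt; n-BuLi, TMEDA, −78 °C; TMSCl, −78 °C to rt; aq. NaHSO4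
Reagents that add atoms: chlorotrimethylsilane, C[Si](C)(C)Cl; tert-butyldimethylsilyl triflate, CC(C)(C)[Si](C)(C)OS(=O)(=O)C(F)(F)F (its silyl group stays only in 6 and 7)
Why: Directed ortho-metalation: N-silylation to 6 blocks N–H deprotonation and loss of isocyanate, the carbamate guides n-BuLi to C6 (its only free ortho position), TMSCl traps the aryllithium as 7, and aqueous NaHSO4 removes the N-silyl group. The low temperature and the strong carbamate director should outrun lithiation between the two ether oxygens and at the benzylic CH2.

Step 5
Reactants: 8 2-(benzyloxy)-4-methoxy-6-(trimethylsilyl)phenyl N-(propan-2-yl)carbamate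
Product: 10 2-(benzyloxy)-4-methoxy-6-(trimethylsilyl)phenyl trifluoromethanesulfonate, via silyl phenol 9 (not isolated)
Conditions: DBU, Et2NH, MeCN, 40 °C; PhNTf2, rt
Reagents that add atoms: N-phenylbis(trifluoromethanesulfonimide), O=S(=O)(N(c1ccccc1)S(=O)(=O)C(F)(F)F)C(F)(F)F
Why: DBU removes the carbamate N–H proton and phenoxide 9 is expelled (E1cB), Et2NH scavenges the isocyanate as a urea, and PhNTf2 sulfonylates the phenoxide in the same flask; the mild conditions keep the aryl–silicon bond.

Step 6
Reactants: 11 7-hydroxy-2,2-dimethylchroman-4-one
Product: 12 7-(benzyloxy)-2,2-dimethylchroman-4-one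
Conditions: BnBr, K2CO3, DMF, 60 °C
Reagents that add atoms: benzyl bromide, BrCc1ccccc1
Why: Williamson ether synthesis on the only phenol; the ketone and the tertiary ether are inert to carbonate.

Step 7
Reactants: 12 7-(benzyloxy)-2,2-dimethylchroman-4-one; 13 methyl propiolate
Product: 16 methyl (3Z,5Z)-9-(benzyloxy)-2,2-dimethyl-6-(pyrrolidin-1-yl)-2H-1-benzoxocine-5-carboxylate, via chromene enamine 14 (not isolated), via cyclobutene adduct 15 (not isolated)
Conditions: pyrrolidine, TiCl4, toluene, 0 °C to rt; filtration under N2, concentration; 13, toluene, rt to 80 °C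
Reagents that add atoms: pyrrolidine, C1CCNC1
Why: TiCl4-mediated condensation gives enamine 14, whose nucleophilic C3 adds to the alkyne terminus of 13; the zwitterion closes to cyclobutene 15 (formal [2+2] cycloaddition) and the push–pull ring opens with cleavage of the former C3–C4 bond, the enamine–acetylenic ester two-carbon ring enlargement. The ester ends up on the carbon next to the amine-bearing carbon and both ring double bonds are cis, as the ring demands.

Step 8
Reactants: 16 methyl (3Z,5Z)-9-(benzyloxy)-2,2-dimethyl-6-(pyrrolidin-1-yl)-2H-1-benzoxocine-5-carboxylate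
Product: 18 methyl 9-(benzyloxy)-2,2-dimethyl-6-oxo-3,4,5,6-tetrahydro-2H-1-benzoxocine-5-carboxylate, via saturated enamino ester 17 (not isolated)
Conditions: H2 (1 atm), 5% Pd/C, 2,2'-bipyridyl (0.5 equiv), EtOAc, rt; filtration; 1 M HCl, THF, rt
Reagents that add atoms: water, O
Why: Catalytic hydrogenation of the cis-disubstituted C3=C4 bond; the tetrasubstituted push–pull enamino ester bond is inert and the nitrogen additive suppresses hydrogenolysis of the aryl benzyl ether. Dilute acid then hydrolyses the vinylogous carbamate 17 by C-protonation and iminium hydrolysis.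

Step 9
Reactants: 18 methyl 9-(benzyloxy)-2,2-dimethyl-6-oxo-3,4,5,6-tetrahydro-2H-1-benzoxocine-5-carboxylate
Product: 19 methyl (5Z)-9-(benzyloxy)-6-methoxy-2,2-dimethyl-3,4-dihydro-2H-1-benzoxocine-5-carboxylate
Conditions: TMSCHN2, i-Pr2NEt, MeCN–MeOH, rt
Reagents that add atoms: (trimethylsilyl)diazomethane, C[Si](C)(C)C=[N+]=[N-]
Why: O-Methylation of the enol by a diazoalkane: proton transfer gives a diazonium–enolate ion pair that collapses on oxygen, so C-methylation to a quaternary centre is avoided; the Z geometry is imposed by the ring.

Step 10
Reactants: 19 methyl (5Z)-9-(benzyloxy)-6-methoxy-2,2-dimethyl-3,4-dihydro-2H-1-benzoxocine-5-carboxylate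
Product: 20 (5Z)-9-(benzyloxy)-6-methoxy-2,2-dimethyl-3,4-dihydro-2H-1-benzoxocine-5-carboxylic acid
Conditions: LiOH, THF–MeOH–H2O, 60 °C; 1 M HCl to pH 4, 0 °C
Reagents that add atoms: lithium hydroxide, [Li+].[OH-]
Why: Saponification of the methyl ester; the enol ether is stable to base, and brief cold acidification to pH 4 should free the acid without hydrolysing it.

Step 11
Reactants: 20 (5Z)-9-(benzyloxy)-6-methoxy-2,2-dimethyl-3,4-dihydro-2H-1-benzoxocine-5-carboxylic acid; 10 2-(benzyloxy)-4-methoxy-6-(trimethylsilyl)phenyl trifluoromethanesulfonate
Product: 21 [2-(benzyloxy)-6-hydroxy-4-methoxyphenyl][(5Z)-9-(benzyloxy)-6-methoxy-2,2-dimethyl-3,4-dihydro-2H-1-benzoxocin-5-yl]methanone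
Conditions: CsF (4 equiv), THF, 125 °C, sealed tube
Reagents that add atoms: none
Why: CsF removes the silyl group of 10 and triflate leaves, releasing 3-benzyloxy-5-methoxybenzyne, while 20 is converted into its caesium carboxylate. The carboxylate oxygen adds to the aryne carbon remote from the benzyloxy group, because attack there places the developing aryl anion on the carbon next to the inductively withdrawing oxygen; this forms O1–C8a and puts the anion on C4a. The anion attacks the carbonyl of its own aryl ester in a 4-exo-trig mode and the four-membered alkoxide opens by C–O cleavage to the ketone phenoxide, which forms C4–C4a. The closest known reaction type is the insertion of arynes into the C–O bond of carboxylic acids to give ortho-hydroxyaryl ketones, which is also known for α,β-unsaturated acids. No ring remains closed (the four-membered ring is transient) and no stereocentre is formed; the Z enol ether is untouched. The step needs regioselective addition, secured by the C5 benzyloxy group beside the triple bond, and acyl transfer faster than protonation of the aryl anion, favoured by aprotic THF, the high temperature and the binding of HF as CsHF2. Conjugate attack of the aryl anion is disfavoured because the β-carbon is fully substituted, and any 21 that already closes to 22 in the basic medium is carried into step 12, where both converge.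

Step 12
Reactants: 21 [2-(benzyloxy)-6-hydroxy-4-methoxyphenyl][(5Z)-9-(benzyloxy)-6-methoxy-2,2-dimethyl-3,4-dihydro-2H-1-benzoxocin-5-yl]methanone
Product: 22 5,4'-di-O-benzylcyclointegrin (flavone numbering: 5-benzyloxy, 7-methoxy, 4'-benzyloxy; C3 joined to the C2' oxygen through CH2CH2C(CH3)2)
Conditions: p-TsOH·H2O (10 mol %), toluene, 50 °C
Reagents that add atoms: none
Why: Acid-catalysed intramolecular addition–elimination (vinylogous transesterification): protonation of the enone gives a cation at the future C2 stabilised by the methoxy group and ring B, the phenol adds and methanol is lost to give the 4-pyranone. Any enol ether hydrolysed to the 1,3-diketone cyclodehydrates to the same product.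

Step 13
Reactants: 22 5,4'-di-O-benzylcyclointegrin
Product: 23 cyclointegrin
Conditions: H2 (1 atm), 10% Pd/C, EtOAc–MeOH, rt
Reagents that add atoms: none
Why: Hydrogenolysis of both aryl benzyl ethers; the tetrasubstituted pyranone double bond, the methyl ether and the non-benzylic tertiary alkyl aryl ether should not be affected.

## Compound list

1 | 2-hydroxy-4-methoxybenzaldehyde | COc1ccc(C=O)c(O)c1 | starting material
2 | 2-(benzyloxy)-4-methoxybenzaldehyde | COc1ccc(C=O)c(OCc2ccccc2)c1 | intermediate
3 | 2-(benzyloxy)-4-methoxyphenyl formate | COc1ccc(OC=O)c(OCc2ccccc2)c1 | intermediate (not isolated)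
4 | 2-(benzyloxy)-4-methoxyphenol | COc1ccc(O)c(OCc2ccccc2)c1 | intermediate
5 | 2-(benzyloxy)-4-methoxyphenyl N-(propan-2-yl)carbamate | COc1ccc(OC(=O)NC(C)C)c(OCc2ccccc2)c1 | intermediate
6 | 2-(benzyloxy)-4-methoxyphenyl N-[tert-butyl(dimethyl)silyl]-N-(propan-2-yl)carbamate | COc1ccc(OC(=O)N(C(C)C)[Si](C)(C)C(C)(C)C)c(OCc2ccccc2)c1 | intermediate (not isolated)
7 | 2-(benzyloxy)-4-methoxy-6-(trimethylsilyl)phenyl N-[tert-butyl(dimethyl)silyl]-N-(propan-2-yl)carbamate | COc1cc(OCc2ccccc2)c(OC(=O)N(C(C)C)[Si](C)(C)C(C)(C)C)c([Si](C)(C)C)c1 | intermediate (not isolated)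
8 | 2-(benzyloxy)-4-methoxy-6-(trimethylsilyl)phenyl N-(propan-2-yl)carbamate | COc1cc(OCc2ccccc2)c(OC(=O)NC(C)C)c([Si](C)(C)C)c1 | intermediate
9 | 2-(benzyloxy)-4-methoxy-6-(trimethylsilyl)phenol (formed as its amidinium phenoxide) | COc1cc(OCc2ccccc2)c(O)c([Si](C)(C)C)c1 | intermediate (not isolated)
10 | 2-(benzyloxy)-4-methoxy-6-(trimethylsilyl)phenyl trifluoromethanesulfonate | COc1cc(OCc2ccccc2)c(OS(=O)(=O)C(F)(F)F)c([Si](C)(C)C)c1 | intermediate
11 | 7-hydroxy-2,2-dimethylchroman-4-one | CC1(C)CC(=O)c2ccc(O)cc2O1 | starting material
12 | 7-(benzyloxy)-2,2-dimethylchroman-4-one | CC1(C)CC(=O)c2ccc(OCc3ccccc3)cc2O1 | intermediate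
13 | methyl propiolate | COC(=O)C#C | starting material
14 | 1-[7-(benzyloxy)-2,2-dimethyl-2H-chromen-4-yl]pyrrolidine | CC1(C)C=C(N2CCCC2)c2ccc(OCc3ccccc3)cc2O1 | intermediate (not isolated)
15 | methyl 6-(benzyloxy)-3,3-dimethyl-8b-(pyrrolidin-1-yl)-2a,8b-dihydro-3H-cyclobuta[c]chromene-1-carboxylate (cis ring fusion, racemic, one enantiomer drawn) | COC(=O)C1=C[C@H]2[C@]1(N3CCCC3)c3ccc(OCc4ccccc4)cc3OC2(C)C | intermediate (not isolated)
16 | methyl (3Z,5Z)-9-(benzyloxy)-2,2-dimethyl-6-(pyrrolidin-1-yl)-2H-1-benzoxocine-5-carboxylate | COC(=O)/C1=C(\N2CCCC2)c2ccc(OCc3ccccc3)cc2OC(C)(C)/C=C\1 | intermediate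
17 | methyl (5Z)-9-(benzyloxy)-2,2-dimethyl-6-(pyrrolidin-1-yl)-3,4-dihydro-2H-1-benzoxocine-5-carboxylate | COC(=O)/C1=C(\N2CCCC2)c2ccc(OCc3ccccc3)cc2OC(C)(C)CC1 | intermediate (not isolated)
18 | methyl 9-(benzyloxy)-2,2-dimethyl-6-oxo-3,4,5,6-tetrahydro-2H-1-benzoxocine-5-carboxylate (racemic at C5, enolisable) | COC(=O)C1CCC(C)(C)Oc2cc(OCc3ccccc3)ccc2C1=O | intermediate
19 | methyl (5Z)-9-(benzyloxy)-6-methoxy-2,2-dimethyl-3,4-dihydro-2H-1-benzoxocine-5-carboxylate | CO/C1=C(\C(=O)OC)CCC(C)(C)Oc2cc(OCc3ccccc3)ccc12 | intermediate
20 | (5Z)-9-(benzyloxy)-6-methoxy-2,2-dimethyl-3,4-dihydro-2H-1-benzoxocine-5-carboxylic acid | CO/C1=C(\C(O)=O)CCC(C)(C)Oc2cc(OCc3ccccc3)ccc12 | intermediate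
21 | [2-(benzyloxy)-6-hydroxy-4-methoxyphenyl][(5Z)-9-(benzyloxy)-6-methoxy-2,2-dimethyl-3,4-dihydro-2H-1-benzoxocin-5-yl]methanone | CO/C1=C(\C(=O)c2c(O)cc(OC)cc2OCc2ccccc2)CCC(C)(C)Oc2cc(OCc3ccccc3)ccc12 | intermediate
22 | 5,4'-di-O-benzylcyclointegrin | COc1cc(OCc2ccccc2)c2c(=O)c3c(oc2c1)-c1ccc(OCc2ccccc2)cc1OC(C)(C)CC3 | intermediate
23 | cyclointegrin | COc1cc(O)c2c(=O)c3c(oc2c1)-c1ccc(O)cc1OC(C)(C)CC3 | target

## Step count and least certain steps

Total step count: 13. Longest linear sequence: 8 steps (steps 6 to 13 from 11; the branch from 1 through steps 1 to 5 and 11 to 13 is equally long).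

Step 11 (key step).
- Risk: protonation of the aryl anion before acyl transfer, which would stop at simple O-arylation. The vinylogous carbonate carbonyl is a weak electrophile and bound HF is present. Arylation of the product phenoxide by a second aryne, or cycloaddition of the aryne to the enol ether, could also consume material.
- Fallback: it sets out from 18 and rejoins the route at 23. Compound 18 and phloroglucinol A2 are heated without solvent at about 240 °C (short microwave heating), which should give 4'-O-benzyl-7-O-demethylcyclointegrin F1 (the structure of A1). Me2SO4 (1 equiv) and K2CO3 in acetone should methylate only the unchelated 7-hydroxyl to give 4'-O-benzylcyclointegrin F2. Hydrogenolysis over Pd/C then leads to 23.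

Step 7.
- Risk: incomplete enamine formation, because the ketone is deactivated by the para benzyloxy group and flanked by a quaternary carbon. Reversible opening of the pyran ring at the enamine stage is possible, and the addition to 13 may stop at the open-chain adduct without ring enlargement.
- Fallback: it sets out from 12 and comes back at 18. TBSOTf and Et3N in CH2Cl2 convert 12 into tert-butyl{[7-(benzyloxy)-2,2-dimethyl-2H-chromen-4-yl]oxy}dimethylsilane F3. A TiCl4-promoted [2+2] cycloaddition with 13 at −78 °C should give the siloxycyclobutene methyl 6-(benzyloxy)-8b-{[tert-butyl(dimethyl)silyl]oxy}-3,3-dimethyl-2a,8b-dihydro-3H-cyclobuta[c]chromene-1-carboxylate F4. Heating in toluene opens it to methyl (3Z,5Z)-9-(benzyloxy)-6-{[tert-butyl(dimethyl)silyl]oxy}-2,2-dimethyl-2H-1-benzoxocine-5-carboxylate F5. Hydrogenation as in step 8 gives methyl (5Z)-9-(benzyloxy)-6-{[tert-butyl(dimethyl)silyl]oxy}-2,2-dimethyl-3,4-dihydro-2H-1-benzoxocine-5-carboxylate F6, and 1 M HCl in THF cleaves the silyl enol ether to 18.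

Step 4.
- Risk: competing lithiation between the two ether oxygens or at the benzylic CH2 (followed by Wittig rearrangement), or loss of the carbamate if N-silylation is incomplete.
- Fallback: it sets out from 4 and comes back at 10, replacing deprotonation by halogen–metal exchange. NBS with catalytic i-Pr2NH in CH2Cl2 at 0 °C (amine-mediated ortho-bromination, para position blocked) should give 2-(benzyloxy)-6-bromo-4-methoxyphenol F7; the site selectivity of this bromination is the weak point of the fallback. (Me3Si)2NH in refluxing THF gives [2-(benzyloxy)-6-bromo-4-methoxyphenoxy]trimethylsilane F8. n-BuLi at −78 °C triggers bromine–lithium exchange and a 1,3 O-to-C silyl shift to the lithium phenoxide of 9, which Tf2O converts into 10.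

Step 8.
- Risk: hydrogenolysis of the aryl benzyl ether alongside saturation of the alkene, or slow reduction of the alkene next to the quaternary carbon.
- Fallback: it sets out from 16 and comes back at 17, accepting the loss of the benzyl group. Hydrogenation over Pd/C without additive gives methyl (5Z)-9-hydroxy-2,2-dimethyl-6-(pyrrolidin-1-yl)-3,4-dihydro-2H-1-benzoxocine-5-carboxylate F9. BnBr and K2CO3 in DMF restore the benzyl ether to give 17, now isolated, which is hydrolysed to 18 as before.

Step 9.
- Risk: slow or incomplete O-methylation if the enol content of the aryl ketone is low.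
- Fallback: it runs from 18 to 19 without any new compound. HC(OMe)3 with catalytic p-TsOH in MeOH at 50 °C forms the enol ether through the methoxy-stabilised cation and loss of the C5 proton; no enolate is involved, so C-alkylation is excluded.

Step 10.
- Risk: slow hydrolysis of the hindered vinylogous carbonate ester, and on acidification hydrolysis of the enol ether followed by decarboxylation.
- Fallback: it runs from 19 to 20 without any new compound. LiI in refluxing pyridine cleaves the ester methyl by SN2 attack to the lithium carboxylate, which is freed by cold acidification or used as the salt in step 11.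

## Further compounds

F1 | step 11 | 4'-O-benzyl-7-O-demethylcyclointegrin | Oc1cc(O)c2c(=O)c3c(oc2c1)-c1ccc(OCc2ccccc2)cc1OC(C)(C)CC3
F2 | step 11 | 4'-O-benzylcyclointegrin | COc1cc(O)c2c(=O)c3c(oc2c1)-c1ccc(OCc2ccccc2)cc1OC(C)(C)CC3
F3 | step 7 | tert-butyl{[7-(benzyloxy)-2,2-dimethyl-2H-chromen-4-yl]oxy}dimethylsilane | CC1(C)C=C(O[Si](C)(C)C(C)(C)C)c2ccc(OCc3ccccc3)cc2O1
F4 | step 7 | methyl 6-(benzyloxy)-8b-{[tert-butyl(dimethyl)silyl]oxy}-3,3-dimethyl-2a,8b-dihydro-3H-cyclobuta[c]chromene-1-carboxylate (cis ring fusion, racemic, one enantiomer drawn) | COC(=O)C1=C[C@H]2[C@]1(O[Si](C)(C)C(C)(C)C)c1ccc(OCc3ccccc3)cc1OC2(C)C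
F5 | step 7 | methyl (3Z,5Z)-9-(benzyloxy)-6-{[tert-butyl(dimethyl)silyl]oxy}-2,2-dimethyl-2H-1-benzoxocine-5-carboxylate | COC(=O)/C1=C(\O[Si](C)(C)C(C)(C)C)c2ccc(OCc3ccccc3)cc2OC(C)(C)/C=C\1
F6 | step 7 | methyl (5Z)-9-(benzyloxy)-6-{[tert-butyl(dimethyl)silyl]oxy}-2,2-dimethyl-3,4-dihydro-2H-1-benzoxocine-5-carboxylate | COC(=O)/C1=C(\O[Si](C)(C)C(C)(C)C)c2ccc(OCc3ccccc3)cc2OC(C)(C)CC1
F7 | step 4 | 2-(benzyloxy)-6-bromo-4-methoxyphenol | COc1cc(Br)c(O)c(OCc2ccccc2)c1
F8 | step 4 | [2-(benzyloxy)-6-bromo-4-methoxyphenoxy]trimethylsilane | COc1cc(Br)c(O[Si](C)(C)C)c(OCc2ccccc2)c1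
F9 | step 8 | methyl (5Z)-9-hydroxy-2,2-dimethyl-6-(pyrrolidin-1-yl)-3,4-dihydro-2H-1-benzoxocine-5-carboxylate | COC(=O)/C1=C(\N2CCCC2)c2ccc(O)cc2OC(C)(C)CC1
F0 | step 9 | none | none
F0 | step 10 | none | none
A1 | alternative 1 | 4'-O-benzyl-7-O-demethylcyclointegrin | Oc1cc(O)c2c(=O)c3c(oc2c1)-c1ccc(OCc2ccccc2)cc1OC(C)(C)CC3
A2 | alternative 1 | phloroglucinol | Oc1cc(O)cc(O)c1
A3 | alternative 2 | (Z)-didehydro-5,4'-di-O-benzylcyclointegrin | COc1cc(OCc2ccccc2)c2c(=O)c3c(oc2c1)-c1ccc(OCc2ccccc2)cc1OC(C)(C)/C=C\3
A4 | alternative 2 | 5-(benzyloxy)-2-{4-(benzyloxy)-2-[(2-methylbut-3-en-2-yl)oxy]phenyl}-3-ethenyl-7-methoxy-4H-chromen-4-one | COc1cc(OCc2ccccc2)c2c(=O)c(C=C)c(oc2c1)-c1ccc(OCc2ccccc2)cc1OC(C)(C)C=C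
A5 | alternative 3 | 9-(benzyloxy)-5-[2,6-bis(benzyloxy)-4-methoxybenzoyl]-2,2-dimethyl-2,3,4,5-tetrahydro-6H-1-benzoxocin-6-one (racemic, enolisable) | COc1cc(OCc2ccccc2)c(C(=O)C2CCC(C)(C)Oc3cc(OCc4ccccc4)ccc3C2=O)c(OCc2ccccc2)c1
A6 | alternative 3 | 1-[2,6-bis(benzyloxy)-4-methoxyphenyl]-5-[5-(benzyloxy)-2-bromophenoxy]-5-methylhexan-1-one | COc1cc(OCc2ccccc2)c(C(=O)CCCC(C)(C)Oc2cc(OCc3ccccc3)ccc2Br)c(OCc2ccccc2)c1
A7 | alternative 3 | carbon monoxide | [C-]#[O+]
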